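**Retrosynthetic overview**
- The target comes from a 3‑oxo‑oxolane by hydroxyl‑directed ketone reduction and hydrogenolysis of three benzyl ethers; the ketone comes from an oxolane‑3,3‑dicarboxylate by oxidative bis‑decarboxylation, so the C3 carbinol is a masked geminal diester.
- Key disconnection: the oxolane O1–C5 and C2–C3 bonds, made together by a Lewis‑acid (3+2) annulation of a cis‑2‑aryl‑3‑(silyloxymethyl)cyclopropane‑1,1‑diester (temporary ring plus activating group) with 2‑[4‑(benzyloxy)‑3‑methoxyphenyl]acetaldehyde.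
- Enabling feature: oxolane C5 is benzylic to the benzo ring of the dihydrobenzofuran, whose furan oxygen sits para to it (7‑OMe on the same ring), so C5 can carry positive charge; the oxolane is 2,5‑cis across its ring oxygen and C3 bears only O and H.
- The cyclopropane comes from a Z‑alkene by copper‑carbene malonate transfer; the Z‑alkene comes from the C5 bromide of the dihydrobenzofuran by Sonogashira coupling and semi‑hydrogenation.
- Ring order: furan ring of the dihydrobenzofuran first (Rh‑carbene C–H insertion, cis), cyclopropane second, oxolane last.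

Key step: step 13

Remark: the sense of induction of the chiral catalysts in steps 4 and 10 is assumed as drawn; if either gives the opposite sense, its mirror‑image ligand set is used.
Remark: triisopropyl(prop‑2‑yn‑1‑yloxy)silane (10) is taken as a purchased compound.
Abbreviations used in names: Ar = (2R,3R)‑2‑[4‑(benzyloxy)‑3‑methoxyphenyl]‑3‑[(benzyloxy)methyl]‑7‑methoxy‑2,3‑dihydro‑1‑benzofuran‑5‑yl (2,3‑cis); TIPS = triisopropylsilyl; Bn = benzyl.

**Route**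

Step 1
Reactants: 1 4‑bromo‑2‑methoxyphenol
Product: 2 4‑bromo‑2‑iodo‑6‑methoxyphenol
Conditions: N‑iodosuccinimide, TsOH (cat.), MeCN, 0 °C to rt
Reagents that add atoms: N‑iodosuccinimide, O=C1CCC(=O)N1I
Why: Electrophilic aromatic iodination; the free phenol directs iodine to its only open ortho position (para carries bromine), and no stereocentre is involved.

Step 2
Reactants: 2 4‑bromo‑2‑iodo‑6‑methoxyphenol; 3 [4‑(benzyloxy)‑3‑methoxyphenyl]methanol
Product: 4 1‑(benzyloxy)‑4‑[(4‑bromo‑2‑iodo‑6‑methoxyphenoxy)methyl]‑2‑methoxybenzene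
Conditions: PPh3, diisopropyl azodicarboxylate, THF, 0 °C to rt
Reagents that add atoms: none
Why: Mitsunobu etherification of an acidic phenol with a primary benzylic alcohol joins the two aryl units under neutral conditions that leave both aryl halides untouched.

Step 3
Reactants: 4 1‑(benzyloxy)‑4‑[(4‑bromo‑2‑iodo‑6‑methoxyphenoxy)methyl]‑2‑methoxybenzene; 5 ethyl diazoacetate
Product: 6 ethyl 2‑[2‑{[4‑(benzyloxy)‑3‑methoxyphenyl]methoxy}‑5‑bromo‑3‑methoxyphenyl]‑2‑diazoacetate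
Conditions: Pd(PPh3)4 (5 mol%), Ag2CO3 (0.5 equiv), Et3N, toluene, rt
Reagents that add atoms: none
Why: Palladium‑catalysed cross‑coupling of an aryl iodide with a diazoacetate that keeps the diazo group; at room temperature zerovalent palladium inserts into C–I and not into C–Br.

Step 4
Reactants: 6 ethyl 2‑[2‑{[4‑(benzyloxy)‑3‑methoxyphenyl]methoxy}‑5‑bromo‑3‑methoxyphenyl]‑2‑diazoacetate
Product: 7 ethyl (2R,3S)‑2‑[4‑(benzyloxy)‑3‑methoxyphenyl]‑5‑bromo‑7‑methoxy‑2,3‑dihydro‑1‑benzofuran‑3‑carboxylate (2,3‑cis)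
Conditions: Rh2(S‑PTTL)4 [dirhodium tetrakis(N‑phthaloyl‑(S)‑tert‑leucinate)] (2 mol%), toluene, −60 °C
Reagents that add atoms: none
Why: Intramolecular 1,5 C–H insertion of the rhodium carbene into the benzylic ether methylene closes the furan ring; the chiral carboxylate ligands select the enantiotopic C–H bond and the compact insertion transition state places aryl and ester cis, setting C2 as R and C3 as S.

Step 5
Reactants: 7 ethyl (2R,3S)‑2‑[4‑(benzyloxy)‑3‑methoxyphenyl]‑5‑bromo‑7‑methoxy‑2,3‑dihydro‑1‑benzofuran‑3‑carboxylate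
Product: 8 [(2R,3R)‑2‑[4‑(benzyloxy)‑3‑methoxyphenyl]‑5‑bromo‑7‑methoxy‑2,3‑dihydro‑1‑benzofuran‑3‑yl]methanol (2,3‑cis)
Conditions: i‑Bu2AlH (3 equiv), CH2Cl2, −78 °C to −20 °C
Reagents that add atoms: none
Why: Ester reduction with a Lewis‑acidic, non‑basic hydride at low temperature gives the primary alcohol without epimerising the base‑sensitive cis ester (the C3 descriptor changes only through substituent priority); the aryl bromide is inert.

Step 6
Reactants: 8 [(2R,3R)‑2‑[4‑(benzyloxy)‑3‑methoxyphenyl]‑5‑bromo‑7‑methoxy‑2,3‑dihydro‑1‑benzofuran‑3‑yl]methanol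
Product: 9 (2R,3R)‑2‑[4‑(benzyloxy)‑3‑methoxyphenyl]‑3‑[(benzyloxy)methyl]‑5‑bromo‑7‑methoxy‑2,3‑dihydro‑1‑benzofuran (Ar–Br)
Conditions: NaH, BnBr, n‑Bu4NI (cat.), THF/DMF, 0 °C to rt
Reagents that add atoms: benzyl bromide, BrCc1ccccc1
Why: Williamson etherification protects the primary alcohol as a benzyl ether that survives all later steps and leaves in the final hydrogenolysis.

Step 7
Reactants: 9 Ar–Br; 10 triisopropyl(prop‑2‑yn‑1‑yloxy)silane
Product: 11 triisopropyl{[3‑(Ar)prop‑2‑yn‑1‑yl]oxy}silane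
Conditions: PdCl2(MeCN)2 (3 mol%), XPhos (9 mol%), Cs2CO3, MeCN, 80 °C
Reagents that add atoms: none
Why: Copper‑free Sonogashira coupling; the bulky biarylphosphine allows oxidative addition into the electron‑rich aryl bromide, and the silyl and benzyl ethers are inert.

Step 8
Reactants: 11 triisopropyl{[3‑(Ar)prop‑2‑yn‑1‑yl]oxy}silane
Product: 12 triisopropyl{[(2Z)‑3‑(Ar)prop‑2‑en‑1‑yl]oxy}silane
Conditions: H2 (1 atm), Pd/CaCO3 poisoned with Pb(OAc)2, quinoline, EtOAc, rt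
Reagents that add atoms: none
Why: Lindlar semi‑hydrogenation delivers both hydrogens to one face of the alkyne and so gives the Z‑alkene; the poisoned catalyst leaves the benzyl ethers intact.

Step 9
Reactants: 13 dimethyl malonate
Product: 14 dimethyl 2‑(phenyl‑λ3‑iodanylidene)malonate (iodonium ylide)
Conditions: PhI(OAc)2, KOH, MeCN, 0 °C
Reagents that add atoms: (diacetoxyiodo)benzene, CC(=O)OI(OC(C)=O)c1ccccc1
Why: Condensation of the malonate carbanion with the trivalent iodine diacetate gives the iodonium ylide, a storable malonate carbene precursor.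

Step 10
Reactants: 12 triisopropyl{[(2Z)‑3‑(Ar)prop‑2‑en‑1‑yl]oxy}silane; 14 dimethyl 2‑(phenyl‑λ3‑iodanylidene)malonate
Product: 15 dimethyl (2R,3R)‑2‑(Ar)‑3‑{[(triisopropylsilyl)oxy]methyl}cyclopropane‑1,1‑dicarboxylate (Ar and CH2OTIPS cis)
Conditions: Cu(MeCN)4PF6 (5 mol%), chiral side‑arm‑modified bis(oxazoline) ligand (6 mol%), 4 Å MS, toluene, 0 °C to rt
Reagents that add atoms: none
Why: Copper‑carbene cyclopropanation with an iodonium ylide; carbene transfer is concerted, so the Z geometry becomes the cis relation of aryl and silyloxymethyl groups, the chiral bis(oxazoline) selects the alkene face to give the (2R,3R) isomer, and the bulky silyl ether suppresses oxonium ylide formation.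

Step 11
Reactants: 16 4‑(2‑hydroxyethyl)‑2‑methoxyphenol
Product: 17 2‑[4‑(benzyloxy)‑3‑methoxyphenyl]ethan‑1‑ol
Conditions: BnBr, K2CO3, acetone, reflux
Reagents that add atoms: benzyl bromide, BrCc1ccccc1
Why: Williamson etherification is selective for the phenol, which is far more acidic than the primary alcohol toward the weak base.

Step 12
Reactants: 17 2‑[4‑(benzyloxy)‑3‑methoxyphenyl]ethan‑1‑ol
Product: 18 2‑[4‑(benzyloxy)‑3‑methoxyphenyl]acetaldehyde
Conditions: Dess–Martin periodinane, CH2Cl2, 0 °C to rt; used at once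
Reagents that add atoms: none
Why: Dess–Martin oxidation stops at the aldehyde under non‑basic conditions, which suits an enolisable arylacetaldehyde.

Step 13
Reactants: 15 dimethyl (2R,3R)‑2‑(Ar)‑3‑{[(triisopropylsilyl)oxy]methyl}cyclopropane‑1,1‑dicarboxylate; 18 2‑[4‑(benzyloxy)‑3‑methoxyphenyl]acetaldehyde
Product: 19 dimethyl (2S,4R,5S)‑5‑(Ar)‑2‑{[4‑(benzyloxy)‑3‑methoxyphenyl]methyl}‑4‑{[(triisopropylsilyl)oxy]methyl}oxolane‑3,3‑dicarboxylate
Conditions: SnCl4 (20 mol%), CH2Cl2, 4 Å MS, −78 °C to −40 °C, slow addition of 18 (2 equiv)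
Reagents that add atoms: none
Why: SnCl4 chelates the geminal diester of 15 and polarises the bond between the diester carbon and the benzylic carbon, whose positive character is supported by the para furan oxygen of the dihydrobenzofuran; the carbonyl oxygen of 18 attacks this carbon from the back side of the breaking bond, and the resulting O‑alkylated aldehyde (oxocarbenium ion) is captured by the tin malonate enolate, so the O1–C5 and C2–C3 bonds form in one operation. This is the Lewis‑acid‑catalysed (3+2) annulation of donor–acceptor cyclopropane‑1,1‑diesters with aldehydes, a reaction type established for aliphatic aldehydes and for 2,3‑disubstituted cyclopropanes. The oxolane closes by an intramolecular aldol‑type attack of the enolate carbon on the oxocarbenium carbon, a 5‑(enolexo)‑endo‑trig closure. C5 is set by inversion at the benzylic cyclopropane carbon, which places the aryl group trans to the C4 substituent carried over unchanged from the cyclopropane, and C2 is set in the envelope transition state of ring closure, where the arylmethyl group and the C5 aryl group both sit pseudo‑equatorial and give the 2,5‑cis oxolane. The step needs stereospecific opening instead of free ionisation, and capture of the aldehyde as an oxygen nucleophile before it enolises: the cis arrangement of aryl and silyloxymethyl groups in 15 makes the invertive path and any thermodynamic drift converge on the same 4,5‑trans isomer, and low temperature with slow addition of 18 keeps aldol self‑condensation and ionisation of the other benzylic ethers back.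

Step 14
Reactants: 19 dimethyl (2S,4R,5S)‑5‑(Ar)‑2‑{[4‑(benzyloxy)‑3‑methoxyphenyl]methyl}‑4‑{[(triisopropylsilyl)oxy]methyl}oxolane‑3,3‑dicarboxylate
Product: 20 (2S,4R,5S)‑5‑(Ar)‑2‑{[4‑(benzyloxy)‑3‑methoxyphenyl]methyl}‑4‑{[(triisopropylsilyl)oxy]methyl}oxolane‑3,3‑dicarboxylic acid
Conditions: KOH (excess), MeOH/THF/H2O, 65 °C; then 1 M HCl to pH 3 at 0 °C
Reagents that add atoms: potassium hydroxide, [K+].[OH-]
Why: Saponification of the two hindered methyl esters; the TIPS ether and the benzyl ethers resist aqueous base and no stereocentre is enolisable.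

Step 15
Reactants: 20 (2S,4R,5S)‑5‑(Ar)‑2‑{[4‑(benzyloxy)‑3‑methoxyphenyl]methyl}‑4‑{[(triisopropylsilyl)oxy]methyl}oxolane‑3,3‑dicarboxylic acid
Product: 22 (2S,4R,5S)‑5‑(Ar)‑2‑{[4‑(benzyloxy)‑3‑methoxyphenyl]methyl}‑4‑{[(triisopropylsilyl)oxy]methyl}oxolan‑3‑one, via geminal diacetate 21 (not isolated)
Conditions: Pb(OAc)4 (2.5 equiv), pyridine, benzene, 60 °C; aqueous NaHCO3 work‑up, silica gel
Reagents that add atoms: lead tetraacetate, CC(=O)O[Pb](OC(C)=O)(OC(C)=O)OC(C)=O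
Why: Oxidative bis‑decarboxylation of a disubstituted malonic acid; two successive decarboxylative acetoxylations give the geminal diacetate, which hydrolyses to the ketone on work‑up, so the activating group leaves as CO2 and the ketone never meets the basic medium.

Step 16
Reactants: 22 (2S,4R,5S)‑5‑(Ar)‑2‑{[4‑(benzyloxy)‑3‑methoxyphenyl]methyl}‑4‑{[(triisopropylsilyl)oxy]methyl}oxolan‑3‑one
Product: 23 (2S,4R,5S)‑5‑(Ar)‑2‑{[4‑(benzyloxy)‑3‑methoxyphenyl]methyl}‑4‑(hydroxymethyl)oxolan‑3‑one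
Conditions: HF·pyridine, pyridine/THF, 0 °C to rt
Reagents that add atoms: none
Why: Fluoride‑mediated desilylation under buffered, weakly acidic conditions frees the primary alcohol without retro‑aldol cleavage or β‑elimination of the β‑hydroxy ketone.

Step 17
Reactants: 23 (2S,4R,5S)‑5‑(Ar)‑2‑{[4‑(benzyloxy)‑3‑methoxyphenyl]methyl}‑4‑(hydroxymethyl)oxolan‑3‑one
Product: 24 (2S,3S,4S,5S)‑5‑(Ar)‑2‑{[4‑(benzyloxy)‑3‑methoxyphenyl]methyl}‑4‑(hydroxymethyl)oxolan‑3‑ol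
Conditions: Me4NBH(OAc)3, MeCN/AcOH, −30 °C to −20 °C
Reagents that add atoms: none
Why: Hydroxyl‑directed (Evans–Saksena) reduction; the C4 hydroxymethyl group binds the acetoxyborohydride and delivers hydride to the ketone face it occupies, so the new C3 hydroxyl ends trans to CH2OH and cis to the C2 arylmethyl group (3S).

Step 18
Reactants: 24 (2S,3S,4S,5S)‑5‑(Ar)‑2‑{[4‑(benzyloxy)‑3‑methoxyphenyl]methyl}‑4‑(hydroxymethyl)oxolan‑3‑ol
Product: 25 (2S,3S,4S,5S)‑2‑[(4‑hydroxy‑3‑methoxyphenyl)methyl]‑5‑[(2R,3R)‑2‑(4‑hydroxy‑3‑methoxyphenyl)‑3‑(hydroxymethyl)‑7‑methoxy‑2,3‑dihydro‑1‑benzofuran‑5‑yl]‑4‑(hydroxymethyl)oxolan‑3‑ol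
Conditions: H2 (1 atm), Pd(OH)2/C, EtOAc/MeOH, rt, stopped at full conversion
Reagents that add atoms: none
Why: Hydrogenolysis of the two aryl benzyl ethers and the alkyl benzyl ether under neutral conditions; short exposure should keep the benzylic C–O bonds of both oxygen heterocycles.

**Compound list**
1 | 4‑bromo‑2‑methoxyphenol | COc1cc(Br)ccc1O | starting material
2 | 4‑bromo‑2‑iodo‑6‑methoxyphenol | COc1cc(Br)cc(I)c1O | intermediate
3 | [4‑(benzyloxy)‑3‑methoxyphenyl]methanol | COc1cc(CO)ccc1OCc1ccccc1 | starting material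
4 | 1‑(benzyloxy)‑4‑[(4‑bromo‑2‑iodo‑6‑methoxyphenoxy)methyl]‑2‑methoxybenzene | COc1cc(Br)cc(I)c1OCc1ccc(OCc2ccccc2)c(OC)c1 | intermediate
5 | ethyl diazoacetate | CCOC(=O)C=[N+]=[N-] | starting material
6 | ethyl 2‑[2‑{[4‑(benzyloxy)‑3‑methoxyphenyl]methoxy}‑5‑bromo‑3‑methoxyphenyl]‑2‑diazoacetate | CCOC(=O)C(=[N+]=[N-])c1cc(Br)cc(OC)c1OCc1ccc(OCc2ccccc2)c(OC)c1 | intermediate
7 | ethyl (2R,3S)‑2‑[4‑(benzyloxy)‑3‑methoxyphenyl]‑5‑bromo‑7‑methoxy‑2,3‑dihydro‑1‑benzofuran‑3‑carboxylate (cis) | Brc1cc(OC)c2c(c1)[C@H](C(=O)OCC)[C@H](c1ccc(OCc3ccccc3)c(OC)c1)O2 | intermediate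
8 | [(2R,3R)‑2‑[4‑(benzyloxy)‑3‑methoxyphenyl]‑5‑bromo‑7‑methoxy‑2,3‑dihydro‑1‑benzofuran‑3‑yl]methanol (cis) | Brc1cc(OC)c2c(c1)[C@H](CO)[C@H](c1ccc(OCc3ccccc3)c(OC)c1)O2 | intermediate
9 | (2R,3R)‑2‑[4‑(benzyloxy)‑3‑methoxyphenyl]‑3‑[(benzyloxy)methyl]‑5‑bromo‑7‑methoxy‑2,3‑dihydro‑1‑benzofuran (Ar–Br) | Brc1cc(OC)c2c(c1)[C@H](COCc1ccccc1)[C@H](c1ccc(OCc3ccccc3)c(OC)c1)O2 | intermediate
10 | triisopropyl(prop‑2‑yn‑1‑yloxy)silane | C#CCO[Si](C(C)C)(C(C)C)C(C)C | starting material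
11 | triisopropyl{[3‑(Ar)prop‑2‑yn‑1‑yl]oxy}silane | CC(C)[Si](C(C)C)(C(C)C)OCC#Cc1cc(OC)c2c(c1)[C@H](COCc1ccccc1)[C@H](c1ccc(OCc3ccccc3)c(OC)c1)O2 | intermediate
12 | triisopropyl{[(2Z)‑3‑(Ar)prop‑2‑en‑1‑yl]oxy}silane | CC(C)[Si](C(C)C)(C(C)C)OC/C=C\c1cc(OC)c2c(c1)[C@H](COCc1ccccc1)[C@H](c1ccc(OCc3ccccc3)c(OC)c1)O2 | intermediate
13 | dimethyl malonate | COC(=O)CC(=O)OC | starting material
14 | dimethyl 2‑(phenyl‑λ3‑iodanylidene)malonate | COC(=O)[C-](C(=O)OC)[I+]c1ccccc1 | intermediate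
15 | dimethyl (2R,3R)‑2‑(Ar)‑3‑{[(triisopropylsilyl)oxy]methyl}cyclopropane‑1,1‑dicarboxylate (cis) | CC(C)[Si](C(C)C)(C(C)C)OC[C@@H]1[C@H](c2cc(OC)c3c(c2)[C@H](COCc2ccccc2)[C@H](c2ccc(OCc4ccccc4)c(OC)c2)O3)C1(C(=O)OC)C(=O)OC | intermediate
16 | 4‑(2‑hydroxyethyl)‑2‑methoxyphenol | COc1cc(CCO)ccc1O | starting material
17 | 2‑[4‑(benzyloxy)‑3‑methoxyphenyl]ethan‑1‑ol | COc1cc(CCO)ccc1OCc1ccccc1 | intermediate
18 | 2‑[4‑(benzyloxy)‑3‑methoxyphenyl]acetaldehyde | COc1cc(CC=O)ccc1OCc1ccccc1 | intermediate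
19 | dimethyl (2S,4R,5S)‑5‑(Ar)‑2‑{[4‑(benzyloxy)‑3‑methoxyphenyl]methyl}‑4‑{[(triisopropylsilyl)oxy]methyl}oxolane‑3,3‑dicarboxylate | COc1cc(C[C@@H]2O[C@H](c3cc(OC)c4c(c3)[C@H](COCc3ccccc3)[C@H](c3ccc(OCc5ccccc5)c(OC)c3)O4)[C@@H](CO[Si](C(C)C)(C(C)C)C(C)C)C2(C(=O)OC)C(=O)OC)ccc1OCc1ccccc1 | intermediate
20 | (2S,4R,5S)‑5‑(Ar)‑2‑{[4‑(benzyloxy)‑3‑methoxyphenyl]methyl}‑4‑{[(triisopropylsilyl)oxy]methyl}oxolane‑3,3‑dicarboxylic acid | COc1cc(C[C@@H]2O[C@H](c3cc(OC)c4c(c3)[C@H](COCc3ccccc3)[C@H](c3ccc(OCc5ccccc5)c(OC)c3)O4)[C@@H](CO[Si](C(C)C)(C(C)C)C(C)C)C2(C(O)=O)C(O)=O)ccc1OCc1ccccc1 | intermediate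
21 | (2S,4R,5S)‑5‑(Ar)‑2‑{[4‑(benzyloxy)‑3‑methoxyphenyl]methyl}‑4‑{[(triisopropylsilyl)oxy]methyl}oxolane‑3,3‑diyl diacetate | COc1cc(C[C@@H]2O[C@H](c3cc(OC)c4c(c3)[C@H](COCc3ccccc3)[C@H](c3ccc(OCc5ccccc5)c(OC)c3)O4)[C@@H](CO[Si](C(C)C)(C(C)C)C(C)C)C2(OC(C)=O)OC(C)=O)ccc1OCc1ccccc1 | intermediate (not isolated)
22 | (2S,4R,5S)‑5‑(Ar)‑2‑{[4‑(benzyloxy)‑3‑methoxyphenyl]methyl}‑4‑{[(triisopropylsilyl)oxy]methyl}oxolan‑3‑one | COc1cc(C[C@@H]2O[C@H](c3cc(OC)c4c(c3)[C@H](COCc3ccccc3)[C@H](c3ccc(OCc5ccccc5)c(OC)c3)O4)[C@@H](CO[Si](C(C)C)(C(C)C)C(C)C)C2=O)ccc1OCc1ccccc1 | intermediate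
23 | (2S,4R,5S)‑5‑(Ar)‑2‑{[4‑(benzyloxy)‑3‑methoxyphenyl]methyl}‑4‑(hydroxymethyl)oxolan‑3‑one | COc1cc(C[C@@H]2O[C@H](c3cc(OC)c4c(c3)[C@H](COCc3ccccc3)[C@H](c3ccc(OCc5ccccc5)c(OC)c3)O4)[C@@H](CO)C2=O)ccc1OCc1ccccc1 | intermediate
24 | (2S,3S,4S,5S)‑5‑(Ar)‑2‑{[4‑(benzyloxy)‑3‑methoxyphenyl]methyl}‑4‑(hydroxymethyl)oxolan‑3‑ol | COc1cc(C[C@@H]2O[C@H](c3cc(OC)c4c(c3)[C@H](COCc3ccccc3)[C@H](c3ccc(OCc5ccccc5)c(OC)c3)O4)[C@@H](CO)[C@@H]2O)ccc1OCc1ccccc1 | intermediate
25 | (2S,3S,4S,5S)‑2‑[(4‑hydroxy‑3‑methoxyphenyl)methyl]‑5‑[(2R,3R)‑2‑(4‑hydroxy‑3‑methoxyphenyl)‑3‑(hydroxymethyl)‑7‑methoxy‑2,3‑dihydro‑1‑benzofuran‑5‑yl]‑4‑(hydroxymethyl)oxolan‑3‑ol | COc1cc(C[C@@H]2O[C@H](c3cc(OC)c4c(c3)[C@H](CO)[C@H](c3ccc(O)c(OC)c3)O4)[C@@H](CO)[C@@H]2O)ccc1O | target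

**Totals**
Total step count: 18. Longest linear sequence: 15 steps (steps 1–8, 10, 13–18).

**Steps most likely to fail**

Step 15. The species formed after the first decarboxylation may fragment or eliminate instead of being acetoxylated, or the second decarboxylation may stall, so the ketone does not form cleanly. The fallback sets out from 19 and comes back at 22. Krapcho dealkoxycarbonylation of 19 (LiCl, wet DMSO, 140 °C) should give the mono‑ester methyl 5‑(Ar)‑2‑{[4‑(benzyloxy)‑3‑methoxyphenyl]methyl}‑4‑{[(triisopropylsilyl)oxy]methyl}oxolane‑3‑carboxylate F1 (C2, C4, C5 as in 19; either C3 epimer serves). Enolisation with KN(SiMe3)2 at −78 °C and oxidation with 2‑(phenylsulfonyl)‑3‑phenyloxaziridine should give the α‑hydroxy ester F2; opening of the ring by β‑elimination is stereoelectronically disfavoured because the C2–O bond lies in the enolate plane. LiAlH4 reduction should give the 3‑(hydroxymethyl)oxolan‑3‑ol F3, and NaIO4 cleavage of this 1,2‑diol returns ketone 22.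

Step 13. The very electron‑rich cyclopropane may ionise to a free benzylic cation before the aldehyde is engaged, with loss of stereochemical fidelity at C5 and C2, and the enolisable aldehyde may self‑condense under the Lewis acid. The fallback sets out from 15 and comes back at 20; it uses a temporary lactone tether. n‑Bu4NF removes the silyl group of 15 and the alkoxide closes onto the syn ester to give methyl (1S,5R,6R)‑6‑(Ar)‑2‑oxo‑3‑oxabicyclo[3.1.0]hexane‑1‑carboxylate F4 (aryl endo). The same annulation with 18 should give methyl (1R,5R,6S,8S)‑6‑(Ar)‑8‑{[4‑(benzyloxy)‑3‑methoxyphenyl]methyl}‑2‑oxo‑3,7‑dioxabicyclo[3.3.0]octane‑1‑carboxylate F5, in which the cis ring fusion forces both new substituents onto the convex face whatever the timing of bond formation. KOH hydrolysis of ester and lactone gives the hydroxy diacid (2S,4R,5S)‑5‑(Ar)‑2‑{[4‑(benzyloxy)‑3‑methoxyphenyl]methyl}‑4‑(hydroxymethyl)oxolane‑3,3‑dicarboxylic acid F6, kept as its dipotassium salt. Persilylation (i‑Pr3SiOTf, 2,6‑lutidine) gives the silyl ether bis(triisopropylsilyl) ester F7, and hydrolysis of the two silyl esters (K2CO3, aqueous MeOH) returns 20.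

Step 10. Carbene transfer to the hindered Z‑alkene may show poor facial selectivity under catalyst control, or the carbene may be diverted to oxonium ylides or C–H insertion. The fallback sets out from 12 and comes back at 15. It replaces catalyst control by a stereospecific but face‑unselective cyclopropanation with dimethyl diazomalonate and Rh2(esp)2 [dirhodium bis(α,α,α′,α′‑tetramethyl‑1,3‑benzenedipropionate)]. This should give 15 together with its cis diastereomer dimethyl (2S,3S)‑2‑(Ar)‑3‑{[(triisopropylsilyl)oxy]methyl}cyclopropane‑1,1‑dicarboxylate F8. The two differ as diastereomers because of the dihydrobenzofuran stereocentres and are separated by chromatography; 15 is carried on.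

Further compounds
F1 | step 15 | methyl 5‑(Ar)‑2‑{[4‑(benzyloxy)‑3‑methoxyphenyl]methyl}‑4‑{[(triisopropylsilyl)oxy]methyl}oxolane‑3‑carboxylate | COc1cc(C[C@@H]2O[C@H](c3cc(OC)c4c(c3)[C@H](COCc3ccccc3)[C@H](c3ccc(OCc5ccccc5)c(OC)c3)O4)[C@@H](CO[Si](C(C)C)(C(C)C)C(C)C)C2C(=O)OC)ccc1OCc1ccccc1
F2 | step 15 | methyl 5‑(Ar)‑2‑{[4‑(benzyloxy)‑3‑methoxyphenyl]methyl}‑3‑hydroxy‑4‑{[(triisopropylsilyl)oxy]methyl}oxolane‑3‑carboxylate | COc1cc(C[C@@H]2O[C@H](c3cc(OC)c4c(c3)[C@H](COCc3ccccc3)[C@H](c3ccc(OCc5ccccc5)c(OC)c3)O4)[C@@H](CO[Si](C(C)C)(C(C)C)C(C)C)C2(O)C(=O)OC)ccc1OCc1ccccc1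
F3 | step 15 | 5‑(Ar)‑2‑{[4‑(benzyloxy)‑3‑methoxyphenyl]methyl}‑3‑(hydroxymethyl)‑4‑{[(triisopropylsilyl)oxy]methyl}oxolan‑3‑ol | COc1cc(C[C@@H]2O[C@H](c3cc(OC)c4c(c3)[C@H](COCc3ccccc3)[C@H](c3ccc(OCc5ccccc5)c(OC)c3)O4)[C@@H](CO[Si](C(C)C)(C(C)C)C(C)C)C2(O)CO)ccc1OCc1ccccc1
F4 | step 13 | methyl (1S,5R,6R)‑6‑(Ar)‑2‑oxo‑3‑oxabicyclo[3.1.0]hexane‑1‑carboxylate | COC(=O)[C@@]12C(=O)OC[C@@H]1[C@@H]2c1cc(OC)c2c(c1)[C@H](COCc1ccccc1)[C@H](c1ccc(OCc3ccccc3)c(OC)c1)O2
F5 | step 13 | methyl (1R,5R,6S,8S)‑6‑(Ar)‑8‑{[4‑(benzyloxy)‑3‑methoxyphenyl]methyl}‑2‑oxo‑3,7‑dioxabicyclo[3.3.0]octane‑1‑carboxylate | COc1cc(C[C@@H]2O[C@H](c3cc(OC)c4c(c3)[C@H](COCc3ccccc3)[C@H](c3ccc(OCc5ccccc5)c(OC)c3)O4)[C@H]3COC(=O)[C@@]23C(=O)OC)ccc1OCc1ccccc1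
F6 | step 13 | (2S,4R,5S)‑5‑(Ar)‑2‑{[4‑(benzyloxy)‑3‑methoxyphenyl]methyl}‑4‑(hydroxymethyl)oxolane‑3,3‑dicarboxylic acid | COc1cc(C[C@@H]2O[C@H](c3cc(OC)c4c(c3)[C@H](COCc3ccccc3)[C@H](c3ccc(OCc5ccccc5)c(OC)c3)O4)[C@@H](CO)C2(C(O)=O)C(O)=O)ccc1OCc1ccccc1
F7 | step 13 | bis(triisopropylsilyl) (2S,4R,5S)‑5‑(Ar)‑2‑{[4‑(benzyloxy)‑3‑methoxyphenyl]methyl}‑4‑{[(triisopropylsilyl)oxy]methyl}oxolane‑3,3‑dicarboxylate | COc1cc(C[C@@H]2O[C@H](c3cc(OC)c4c(c3)[C@H](COCc3ccccc3)[C@H](c3ccc(OCc5ccccc5)c(OC)c3)O4)[C@@H](CO[Si](C(C)C)(C(C)C)C(C)C)C2(C(=O)O[Si](C(C)C)(C(C)C)C(C)C)C(=O)O[Si](C(C)C)(C(C)C)C(C)C)ccc1OCc1ccccc1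
F8 | step 10 | dimethyl (2S,3S)‑2‑(Ar)‑3‑{[(triisopropylsilyl)oxy]methyl}cyclopropane‑1,1‑dicarboxylate (cis) | CC(C)[Si](C(C)C)(C(C)C)OC[C@H]1[C@@H](c2cc(OC)c3c(c2)[C@H](COCc2ccccc2)[C@H](c2ccc(OCc4ccccc4)c(OC)c2)O3)C1(C(=O)OC)C(=O)OC
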